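The earlier runs and the new flask are calculated on assumed constants; scatter was added.

| flask | substrate | partner | remark | time |
|---|---|---|---|---|
| gamma | 11 mM | 6.6 mM | the very flask that is asked about, followed so far |  |
| eta | 16 mM | 6.6 mM | run made earlier |  |
| flask | 11 mM | 6.60 mM |  | 40 h |

| run | time / h | substrate / % | target / % |
|---|---|---|---|
| gamma | 1.50 | 44 | 55 |
| gamma | 3.00 | 41 | 60 |
| gamma | 5.00 | 43 | 56 |
| gamma | 6.00 | 41 | 57 |
| gamma | 8.00 | 43 | 57 |
| gamma | 10.0 | 43 | 55 |
| gamma | 12.0 | 42 | 58 |
| eta | 3.00 | 57 | 39 |
| eta | 5.00 | 59 | 38 |
| eta | 8.00 | 56 | 41 |
| eta | 12.0 | 59 | 40 |
| eta | 15.0 | 58 | 39 |
| eta | 25.0 | 57 | 42 |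
| eta | 40.0 | 61 | 42 |

(each reading ± 1.5 percentage points)

- the reaction counts as stopped when no species that holds the substrate changes by six tenths of a point or more over the second half of the time

- the state of affairs at 40 h: stopped, and by what, or still going (all of the substrate has reacted / the partner has run out first / it is still moving / forward and back rates have come level)
- how much of the substrate has reacted by 40 h
- how much target there is at 40 h, in percent of the substrate charged

- Start from the ratio of partner to substrate charged. In gamma and in the flask, which share their charges, it is 60.0%. If each target takes one substrate and one partner, that ratio is the ceiling on target, and partner is the limiting reagent.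
- Turn time first. By hand, a change with a time constant far below the time asked for is flat at that time. Gamma reads level from its first reading at 1.50 h, with target averaging 56.9% and substrate 42.4%.
- Turn partner next. By hand, with substrate held and partner charged below it, the ceiling moves in step with the partner charged. Both runs hold partner at 6.6 mM, so read what gamma leaves: target reads 6.25 mM, so [partner] reads 0.346 mM, a small difference and therefore a rough reading.
- Turn substrate last. By hand, a flask at constant temperature whose forward and back rates are level holds [target]/([substrate][partner]) constant, so the logarithm to base ten of [target]/[partner] rises with that of [substrate]. Gamma's averages give 3.88 mM⁻¹, the read equilibrium constant, and a [target]/[partner] of 1.26 powers of ten.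
- Check that constant on eta, with its larger substrate charge: its averages give 40.1% target and 58.1% substrate, hence 3.90 mM⁻¹.
- Commit, then: the flask stands on gamma's plateau at 40 h, with forward and back rates level, 57.6% reacted and 56.9% target.
- The forecast says forward and back rates have come level, with 57.6% reacted (56.3% to 59.5%) and 57% target (55.5% to 58.8%), noting that “equilibrium lies close to the cap”.
- The flask gives 58.0% reacted and 58.0% target at 40 h: forward and back rates have come level. With substrate and time held, target in the flask has moved by 5 points once partner is down at 6.01 mM.

    substrate + partner ⇌ target (K = 6400 M⁻¹, k = 0.0950 M⁻¹ s⁻¹)

- Now use the read constant on a neighbour flask charged with 27 mM of substrate. Take its [substrate] as the charge less the partner charged, about 20.4 mM, so the reckoned [target]/[partner] is 79.1, which is 1.90 powers of ten. That puts target at 24.1% of the substrate charged, and that neighbour flask holds 24.3%.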